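**Assumption:** the target has no stereocentres or stereogenic double bonds (it is achiral), so the route only has to deliver the constitution given.

## Retrosynthetic overview
1. The C8–O(isovaleryl) bond is made last, by ortho-acyloxylation of the 7-OH flavone santin with diisovaleryl peroxide; C8 is the only free A-ring position.
2. The pyranone ring is cut at C4–C3 and O1–C2: a Rh(III) formyl C–H activation/oxidative annulation of a pentasubstituted salicylaldehyde with the ynol ether MeO–C≡C–C6H4-4-OMe (new step). This brings in C2, C3, 3-OMe and the B ring together.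
3. The salicylaldehyde comes from resorcinol: MOM protection, ortho-lithiation/oxidation/methylation (6-OMe), Ir C–H borylation/oxidation (the future O1), ortho-formylation (the future C4).
4. The ynol ether comes from 4-iodophenol and chloroacetaldehyde dimethyl acetal (stannyl methoxyacetylene, Stille); the peroxide comes from two molecules of isovaleryl chloride and H2O2.
5. Ring order: A and B rings are bought as benzenes and decorated; the C ring is formed in the annulation.

## Route

**Step 1**
Reactants: 1, resorcinol
Product: 2, 1,3-bis(methoxymethoxy)benzene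
Conditions: MOMCl (2.4 equiv), iPr2NEt, CH2Cl2, 0 °C → rt
Reagents that add atoms: chloromethyl methyl ether (two equivalents are incorporated), COCCl
Why: Williamson-type O-alkylation of both phenols; MOM both directs the later ortho-lithiation and comes off with mild acid.

**Step 2**
Reactants: 2, 1,3-bis(methoxymethoxy)benzene
Product: 3, 2,6-bis(methoxymethoxy)phenol
Conditions: n-BuLi, TMEDA, THF, 0 °C → rt; B(OMe)3, −78 °C → rt; then 30% H2O2, aq NaOH, 0 °C
Reagents that add atoms: hydrogen peroxide, OO (the new oxygen; boron is transient)
Why: Directed ortho-metalation at the C–H flanked by both OMOM groups, borate trapping and boronate oxidation.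

**Step 3**
Reactants: 3, 2,6-bis(methoxymethoxy)phenol
Product: 4, 2-methoxy-1,3-bis(methoxymethoxy)benzene
Conditions: MeI, K2CO3, DMF, rt
Reagents that add atoms: iodomethane, CI
Why: Williamson methylation of the phenoxide; this fixes the future 6-OMe.

**Step 4**
Reactants: 4, 2-methoxy-1,3-bis(methoxymethoxy)benzene
Product: 5, 4-methoxy-3,5-bis(methoxymethoxy)phenol
Conditions: [Ir(OMe)(cod)]2 (1.5 mol %), dtbpy (3 mol %), B2pin2, THF, 80 °C; then 30% H2O2, aq NaOH, 0 °C (one pot)
Reagents that add atoms: hydrogen peroxide, OO (the new oxygen; Bpin is transient)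
Why: Sterically controlled Ir-catalysed C–H borylation occurs at the only C–H with no ortho substituent (as for 1,2,3-trimethoxybenzene), and oxidation of the boronate gives the phenol.

**Step 5**
Reactants: 5, 4-methoxy-3,5-bis(methoxymethoxy)phenol
Product: 6, 2-hydroxy-5-methoxy-4,6-bis(methoxymethoxy)benzaldehyde
Conditions: MgCl2, Et3N, (CH2O)n, MeCN, 80 °C
Reagents that add atoms: paraformaldehyde (formaldehyde), C=O
Why: Magnesium phenoxide-mediated ortho-formylation (Casnati/Hansen–Skattebøl); the two ortho positions are equivalent and the basic conditions spare the MOM ethers.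

**Step 6**
Reactants: 7, 4-iodophenol
Product: 8, 4-iodoanisole
Conditions: MeI, K2CO3, acetone, reflux
Reagents that add atoms: iodomethane, CI
Why: Williamson methylation.

**Step 7**
Reactants: 9, chloroacetaldehyde dimethyl acetal
Product: 10, tributyl(methoxyethynyl)stannane (Bu3Sn–C≡C–OMe)
Conditions: LiNEt2 (3.1 equiv), THF, 0 °C; then Bu3SnCl, −78 °C → rt; distil
Reagents that add atoms: tributyltin chloride, CCCC[Sn](Cl)(CCCC)CCCC
Why: Double elimination (MeOH, then HCl) and deprotonation give lithium methoxyacetylide, which is stannylated, as in the known ethoxy series.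

**Step 8**
Reactants: 8, 4-iodoanisole; 10, tributyl(methoxyethynyl)stannane
Product: 11, 1-methoxy-4-(methoxyethynyl)benzene (MeO–C≡C–C6H4-4-OMe)
Conditions: Pd(PPh3)4 (5 mol %), toluene, 80 °C; filter through Et3N-deactivated basic alumina, store cold
Reagents that add atoms: none
Why: Stille coupling of an alkoxyethynylstannane with an aryl iodide; the neutral, Lewis-acid-free conditions preserve the acid-sensitive ynol ether.

**Step 9**
Reactants: 12, isovaleryl chloride (3-methylbutanoyl chloride), 2.0 equiv; both acyl groups of the product come from it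
Product: 13, bis(3-methylbutanoyl) peroxide (diisovaleryl peroxide)
Conditions: 30% aq H2O2 (1.0 equiv per 2.0 equiv of 12), pyridine (2.2 equiv), Et2O, −10 → 0 °C; keep as a cold titrated CHCl3 solution, never concentrate to dryness
Reagents that add atoms: hydrogen peroxide, OO; isovaleryl chloride (the second equivalent), CC(C)CC(=O)Cl
Why: Standard diacyl peroxide synthesis: each O–H of hydrogen peroxide is acylated by one molecule of acid chloride (2 RCOCl + H2O2 → RC(O)O–OC(O)R + 2 HCl, the HCl taken up by pyridine).

**Step 10**
Reactants: 6, 2-hydroxy-5-methoxy-4,6-bis(methoxymethoxy)benzaldehyde; 11, 1-methoxy-4-(methoxyethynyl)benzene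
Product: 14, 3,6-dimethoxy-2-(4-methoxyphenyl)-5,7-bis(methoxymethoxy)-4H-chromen-4-one
Conditions: [Cp*RhCl2]2 (2.5 mol %), CsOPiv (30 mol %), anhydrous Cu(OAc)2 (2.2 equiv), K2CO3 (2 equiv), 4 Å MS, PhCl, 90 °C; 11 (1.5 equiv) added by syringe pump over 4 h
Reagents that add atoms: none
Why: Proposed new method: phenoxide-directed formyl C–H activation gives a five-membered acyl-rhodacycle; the polarised ynol ether then inserts so that the acyl carbon bonds to the electrophilic O-bearing carbon (→ C3-OMe) and Rh sits on the aryl-bearing carbon, and C–O reductive elimination closes O1–C2 with Cu(II) reoxidising Rh(I); the carbonate/sieves buffer and slow addition keep the ynol ether from acid-mediated hydration or addition; the closest known reaction is the Rh-catalysed oxidative annulation of salicylaldehydes with internal (dialkyl/diaryl) alkynes to chromones, with the regiochemistry argued by analogy to Rh(III) annulations of ynamides, and ynol ethers have not been used in it.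

**Step 11**
Reactants: 14, 3,6-dimethoxy-2-(4-methoxyphenyl)-5,7-bis(methoxymethoxy)-4H-chromen-4-one
Product: 15, santin (5,7-dihydroxy-3,6-dimethoxy-2-(4-methoxyphenyl)-4H-chromen-4-one)
Conditions: 3 M HCl, MeOH/THF, 50 °C
Reagents that add atoms: none
Why: Acid cleavage of the MOM acetals; the methyl ethers, including the 3-OMe on the chromone, are stable to dilute acid.

**Step 12**
Reactants: 15, santin; 13, bis(3-methylbutanoyl) peroxide (1.5 equiv)
Product: 16, 5,7-dihydroxy-3,6-dimethoxy-2-(4-methoxyphenyl)-4-oxo-4H-chromen-8-yl 3-methylbutanoate (target)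
Conditions: CHCl3, 40 °C, dark; neutral (pH 7 buffer) work-up
Reagents that add atoms: none
Why: Classical non-radical ortho-acyloxylation of a phenol by a diacyl peroxide (Walling-type O–O heterolysis and shift to the ortho carbon); C8 is the only unsubstituted A-ring carbon, the 5-OH is tied up in a hydrogen bond to C4=O, and the acyl group lands on the new C8 oxygen, leaving 7-OH free; one isovaleric acid is lost.

## Compound list
1 | resorcinol | Oc1cccc(O)c1 | starting material
2 | 1,3-bis(methoxymethoxy)benzene | COCOc1cccc(OCOC)c1 | intermediate
3 | 2,6-bis(methoxymethoxy)phenol | COCOc1cccc(OCOC)c1O | intermediate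
4 | 2-methoxy-1,3-bis(methoxymethoxy)benzene | COCOc1cccc(OCOC)c1OC | intermediate
5 | 4-methoxy-3,5-bis(methoxymethoxy)phenol | COCOc1cc(O)cc(OCOC)c1OC | intermediate
6 | 2-hydroxy-5-methoxy-4,6-bis(methoxymethoxy)benzaldehyde | COCOc1cc(O)c(C=O)c(OCOC)c1OC | intermediate
7 | 4-iodophenol | Oc1ccc(I)cc1 | starting material
8 | 4-iodoanisole | COc1ccc(I)cc1 | intermediate
9 | chloroacetaldehyde dimethyl acetal | COC(CCl)OC | starting material
10 | tributyl(methoxyethynyl)stannane | CCCC[Sn](CCCC)(CCCC)C#COC | intermediate
11 | 1-methoxy-4-(methoxyethynyl)benzene | COC#Cc1ccc(OC)cc1 | intermediate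
12 | isovaleryl chloride | CC(C)CC(=O)Cl | starting material
13 | bis(3-methylbutanoyl) peroxide | CC(C)CC(=O)OOC(=O)CC(C)C | intermediate
14 | 3,6-dimethoxy-2-(4-methoxyphenyl)-5,7-bis(methoxymethoxy)-4H-chromen-4-one | COCOc1cc2oc(-c3ccc(OC)cc3)c(OC)c(=O)c2c(OCOC)c1OC | intermediate
15 | santin (5,7-dihydroxy-3,6,4'-trimethoxyflavone) | COc1ccc(-c2oc3cc(O)c(OC)c(O)c3c(=O)c2OC)cc1 | intermediate
16 | 5,7,8-trihydroxy-3,6,4'-trimethoxyflavone 8-isovalerate | COc1ccc(-c2oc3c(OC(=O)CC(C)C)c(O)c(OC)c(O)c3c(=O)c2OC)cc1 | target

## Summary
Total step count: 12.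
Longest linear sequence: 8 (steps 1–5, 10, 11, 12). The ynol ether branch (steps 6–8) and the peroxide branch (step 9) run in parallel.

Three steps most likely to fail:

1. **Step 10 (proposed new Rh annulation).** Risks are ynol ether hydration, Lewis-acid-promoted aldehyde–alkyne metathesis (leading to a coumarin), or the reverse regiochemistry (a 2-methoxyisoflavone). Fallback, known chemistry:
   - iodinate phenol 5 (NIS) to the o-iodophenol;
   - run a Pd-catalysed carbonylative Sonogashira annulation (PdCl2(PPh3)2, CO, Et2NH) with 4-ethynylanisole, made from 8 and TMS-acetylene, to the 3-unsubstituted flavone;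
   - install 3-OMe by C3 hydroxylation (LDA, B(OMe)3, H2O2, or DMDO) and MeI;
   - rejoin at step 11.

2. **Step 12 (peroxide ortho-acyloxylation).** The 7-OH is a relatively electron-poor phenol, the aliphatic peroxide can homolyse, and 7-O-acylation or acyl migration may compete. Fallback, known chemistry:
   - 7-O-benzylation of 15 (BnBr, K2CO3; the 5-OH stays chelated);
   - Elbs persulfate oxidation (K2S2O8, aq KOH/pyridine, then acid hydrolysis of the sulfate) to the 8-hydroxy compound;
   - 8-O-acylation with isovaleryl chloride;
   - hydrogenolysis (H2, Pd/C).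

3. **Step 8 (Stille coupling to the ynol ether and its isolation).** The product may hydrate to methyl 4-methoxyphenylacetate or decompose on purification. Fallback, known chemistry: Friedel–Crafts acylation of anisole with methoxyacetyl chloride to 2-methoxy-1-(4-methoxyphenyl)ethanone, enol triflate formation (KHMDS, PhNTf2), and KOtBu elimination to 11.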